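**Plan**
- Retrosynthesis: the ether is cut at C14–C15 (alkenyl carbon to OCH2), giving a labdane C13 alkyne, AlMe3 (C16) and a eudesman-4α-yl chloromethyl ether (C15). In the labdane, C4–C5 and C9–C10 are cut together to an acyclic E,E-dienyl 2-methyl-3-oxo ester.
- Enabling feature: C4 of ring A carries a methyl and the C19 carboxyl and is bonded to C5, and C8 of ring B carries the exocyclic C17 methylene, so C4 can start and C8 can end an oxidative radical bicyclisation.
- Forward: geranylacetone (as its dioxolane, so C11–C13 are already in place) is hydroxylated at its E-methyl, brominated and joined to the dianion of (−)-8-phenylmenthyl 2-methylacetoacetate; rings A and B then close in one step.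
- The C3 ketone is removed, the side-chain methyl ketone becomes the terminal alkyne, and methylalumination then alkoxymethylation joins diterpene and sesquiterpene; reduction of the auxiliary ester and reoxidation of C19 give the acid.
- Stereochemistry: C4, C5, C9 and C10 come from chair–chair folding of the E,E-diene (relative) under the 8-phenylmenthyl ester (absolute); eudesmane C5, C7 and C10 come from (+)-β-eudesmol and C4 from α-face epoxidation then hydride opening; 13E comes from syn-carboalumination.

Key step: step 6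

Assumption: the (1R,2S,5R) auxiliary is taken to expose the face of the C4 radical that leads to the 4S,5R,9S,10R series (axial 4β-carboxyl, 10β-methyl), the sense known for such esters in related aryl-terminated cyclisations.
Labdane and eudesmane numbering is used; 8-phenylmenthyl = (1R,2S,5R)-5-methyl-2-(2-phenylpropan-2-yl)cyclohexyl.

**Route**

Step 1
Reactants: 1 geranylacetone, (5E)-6,10-dimethylundeca-5,9-dien-2-one
Product: 2 2-[(3E)-4,8-dimethylnona-3,7-dien-1-yl]-2-methyl-1,3-dioxolane
Conditions: ethylene glycol, PPTS (cat.), benzene, reflux, Dean–Stark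
Reagents that add atoms: ethylene glycol, OCCO
Why: Acid-catalysed ketalisation with azeotropic removal of water masks the methyl ketone against the dianion of step 5 and keeps it distinct from the C3 ketone formed in step 6, and no stereocentre is formed.

Step 2
Reactants: 2 geranylacetone dioxolane
Product: 3 (2E,6E)-2,6-dimethyl-9-(2-methyl-1,3-dioxolan-2-yl)nona-2,6-dien-1-ol
Conditions: SeO2 (0.1 equiv), t-BuOOH (anhydrous, in decane), CH2Cl2, 0 °C to rt
Reagents that add atoms: selenium dioxide, O=[Se]=O (oxygen carrier); tert-butyl hydroperoxide, CC(C)(C)OO (terminal oxidant)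
Why: SeO2-catalysed allylic oxidation (ene reaction then [2,3]-sigmatropic shift) should hydroxylate the E-methyl of the terminal, most accessible trisubstituted alkene and so fix the 2E geometry.

Step 3
Reactants: 3 allylic alcohol
Product: 4 2-[(3E,7E)-9-bromo-4,8-dimethylnona-3,7-dien-1-yl]-2-methyl-1,3-dioxolane
Conditions: CBr4, PPh3, CH2Cl2, 0 °C
Reagents that add atoms: carbon tetrabromide, BrC(Br)(Br)Br
Why: The Appel reaction converts the primary allylic alcohol into the bromide under neutral conditions, without allylic transposition and without touching the ketal.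

Step 4
Reactants: 5 methyl 2-methyl-3-oxobutanoate (racemic); 6 (−)-8-phenylmenthol, (1R,2S,5R)-5-methyl-2-(2-phenylpropan-2-yl)cyclohexan-1-ol
Product: 7 (−)-8-phenylmenthyl 2-methyl-3-oxobutanoate (C2 epimers, interconverting through the enol)
Conditions: DMAP (0.3 equiv), toluene, reflux, methanol removed through 4 Å molecular sieves
Reagents that add atoms: none
Why: DMAP-catalysed transesterification of an enolisable β-keto ester (through the acylketene) with removal of methanol installs the auxiliary, and the labile C2 centre is of no consequence.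

Step 5
Reactants: 7 (−)-8-phenylmenthyl 2-methyl-3-oxobutanoate; 4 allylic bromide
Product: 8 (−)-8-phenylmenthyl (6E,10E)-2,6,10-trimethyl-13-(2-methyl-1,3-dioxolan-2-yl)-3-oxotrideca-6,10-dienoate (C2 epimers)
Conditions: 7, LiN(i-Pr)2 (2.1 equiv), THF, 0 °C; then 4, 0 °C to rt; water quench
Reagents that add atoms: none
Why: γ-Alkylation of the β-keto ester dianion, in which the more basic terminal carbanion displaces the primary allylic bromide by SN2, gives the 2-methyl-3-oxo ester with both E-alkenes in place.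

Step 6
Reactants: 8 dienyl 2-methyl-3-oxo ester
Product: 9 (−)-8-phenylmenthyl 13,13-(ethylenedioxy)-3-oxo-14,15-dinorlabd-8(17)-en-19-oate (4α-methyl, ester carbon C19 axial on the β face, 5α-H, 9α-H, 10β-methyl)
Conditions: Mn(OAc)3·2H2O (2.2 equiv), Cu(OAc)2·H2O (1.0 equiv), KOAc (2 equiv), degassed AcOH, rt, N2; poured into cold aq. NaHCO3
Reagents that add atoms: none
Why: Mn(OAc)3 (trivalent manganese) forms the enolate of the 2-methyl-3-oxo ester and oxidises it to an electrophilic tertiary C4 radical, which adds to C5 of the proximal alkene; the tertiary C10 radical so formed adds to C9 of the distal alkene, and Cu(OAc)2 (divalent copper) captures the tertiary C8 radical and eliminates a C17 hydrogen, two equivalents of Mn(OAc)3 being consumed as the monovalent copper is reoxidised. The closest known reaction type is the Mn(OAc)3/Cu(OAc)2 oxidative free-radical polyene cyclisation of unsaturated 2-alkyl β-keto esters, 8-phenylmenthyl esters included. Ring A closes 6-endo-trig (C4–C5) and ring B closes 6-endo-trig (C9–C10), each mode being enforced because attack at the less substituted alkene carbon leaves a tertiary radical. Chair–chair folding of the E,E-diene sets the relative configuration: C5–H anti to the C10 methyl (trans fusion), the C9 chain equatorial and anti to the C10 methyl, and the ester axial on C4, syn to the C10 methyl, as C19 requires. The absolute configuration of C4, and through the folding that of C5, C9 and C10, comes from the auxiliary, whose phenyl ring covers one face of the planar C4 radical so that C5 bonds to the open face; the C2 epimers of 8 converge because the radical is planar. The step needs exocyclic termination and an intact dioxolane: copper-mediated elimination favours the least substituted alkene, the side chain offers no radical acceptor or β-leaving group, and KOAc buffering at room temperature should keep the ketal.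

Step 7
Reactants: 9 bicyclic keto ester
Product: 10 (−)-8-phenylmenthyl 13,13-(ethylenedioxy)-3β-hydroxy-14,15-dinorlabd-8(17)-en-19-oate
Conditions: NaBH4, MeOH–THF, 0 °C
Reagents that add atoms: none
Why: Borohydride reduction of the ketone (the shielded ester and the ketal are inert) should deliver hydride along the axial α trajectory to give the equatorial 3β-alcohol, a stereocentre that is erased in step 9.

Step 8
Reactants: 10 3β-alcohol
Product: 11 (−)-8-phenylmenthyl 13,13-(ethylenedioxy)-3β-[(imidazol-1-ylcarbonothioyl)oxy]-14,15-dinorlabd-8(17)-en-19-oate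
Conditions: 1,1'-thiocarbonyldiimidazole, DMAP (cat.), 1,2-dichloroethane, 80 °C
Reagents that add atoms: 1,1'-thiocarbonyldiimidazole, S=C(n1ccnc1)n1ccnc1
Why: Thioacylation of the secondary alcohol under neutral conditions (no alkoxide, hence no retro-aldol opening of the β-hydroxy ester) prepares the Barton–McCombie deoxygenation.

Step 9
Reactants: 11 thiocarbonylimidazolide
Product: 12 (−)-8-phenylmenthyl 13,13-(ethylenedioxy)-14,15-dinorlabd-8(17)-en-19-oate
Conditions: Bu3SnH, AIBN (cat.), toluene, 110 °C
Reagents that add atoms: none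
Why: In the Barton–McCombie deoxygenation the stannyl radical adds to sulfur, the secondary C3 radical is released and is reduced by Bu3SnH before it can rearrange, and the remote alkene and the ketal are spectators.

Step 10
Reactants: 12 deoxygenated ketal
Product: 13 (−)-8-phenylmenthyl 13-oxo-14,15-dinorlabd-8(17)-en-19-oate
Conditions: PPTS (cat.), acetone–H2O, 50 °C
Reagents that add atoms: water, O
Why: Mild acid-catalysed ketal hydrolysis releases the methyl ketone without migration of the exocyclic alkene.

Step 11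
Reactants: 13 methyl ketone
Product: 15 (−)-8-phenylmenthyl 15,16-dinorlabd-8(17)-en-13-yn-19-oate, via enol diethyl phosphate 14 (not isolated)
Conditions: LiN(i-Pr)2 (1.1 equiv), THF, −78 °C; ClP(O)(OEt)2, −78 °C to rt; then added to LiN(i-Pr)2 (2.3 equiv), THF, −78 °C to rt; water quench
Reagents that add atoms: none
Why: Conversion of a methyl ketone into a terminal alkyne through the kinetic enol phosphate (deprotonation at the methyl group, O-phosphorylation, base-induced elimination of diethyl phosphate) should be clean because the ester has no α-hydrogen and is too shielded to be attacked.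

Step 12
Reactants: 16 (+)-β-eudesmol, eudesm-4(15)-en-11-ol
Product: 17 11-(triethylsilyloxy)eudesm-4(15)-ene
Conditions: Et3SiOTf, 2,6-lutidine, CH2Cl2, −78 to 0 °C
Reagents that add atoms: triethylsilyl trifluoromethanesulfonate, CC[Si](CC)(CC)OS(=O)(=O)C(F)(F)F
Why: Silylation of the tertiary alcohol with the silyl triflate and a hindered base protects the C11 hydroxyl so that the alkoxymethyl chloride can later be made at O4 only.

Step 13
Reactants: 17 silyl ether
Product: 18 4α,15-epoxy-11-(triethylsilyloxy)eudesmane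
Conditions: mCPBA, NaHCO3, CH2Cl2, 0 °C
Reagents that add atoms: 3-chloroperoxybenzoic acid, O=C(OO)c1cccc(Cl)c1
Why: Prilezhaev epoxidation of the exocyclic alkene should occur from the α face, the β face being blocked by the syn-axial C10 methyl, which places the epoxide oxygen α at C4.

Step 14
Reactants: 18 spiro-epoxide
Product: 19 11-(triethylsilyloxy)eudesman-4α-ol (cryptomeridiol 11-triethylsilyl ether; 4β-methyl axial)
Conditions: LiAlH4, THF, reflux
Reagents that add atoms: none
Why: Hydride opens the epoxide by SN2 at the primary C15, leaving the tertiary 4α-hydroxyl and the axial 4β-methyl with the C4 configuration set in step 13.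

Step 15
Reactants: 19 tertiary alcohol
Product: 20 4α-[(methylsulfanyl)methoxy]-11-(triethylsilyloxy)eudesmane
Conditions: DMSO, Ac2O, AcOH, rt
Reagents that add atoms: dimethyl sulfoxide, CS(C)=O
Why: Pummerer-type thiomethylation (the acetoxysulfonium ion from DMSO and Ac2O gives a thionium ion that the alcohol captures), the standard method for hindered tertiary alcohols, forms the methylthiomethyl ether with the C4–O bond untouched.

Step 16
Reactants: 20 methylthiomethyl ether
Product: 21 4α-(chloromethoxy)-11-(triethylsilyloxy)eudesmane (used crude)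
Conditions: SO2Cl2, CH2Cl2, −78 to 0 °C; volatiles removed in vacuo; used at once
Reagents that add atoms: sulfuryl chloride, O=S(=O)(Cl)Cl
Why: S-Chlorination of the O,S-acetal by SO2Cl2 and loss of methanesulfenyl chloride give the α-chloro ether under non-protic conditions that spare the silyl ether.

Step 17
Reactants: 15 labdane alkyne; 21 eudesmyl chloromethyl ether
Product: 23 (−)-8-phenylmenthyl 15-{[11-(triethylsilyloxy)eudesman-4α-yl]oxy}labda-8(17),13E-dien-19-oate, via alkenyldimethylalane 22 (not isolated)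
Conditions: 15, AlMe3 (3 equiv), Cp2ZrCl2 (0.5 equiv), CH2Cl2, 0 °C to rt; volatiles (excess AlMe3) removed in vacuo; then 21, CH2Cl2, −20 to 0 °C; aq. NaHCO3
Reagents that add atoms: trimethylaluminium, C[Al](C)C
Why: Zirconium-catalysed syn-carboalumination (Negishi) adds methyl to C13 and aluminium to C14 with E geometry, and the alkenylalane is then C-alkoxymethylated by the α-chloro ether (a known trapping of such alanes by chloromethyl ethers), forming C14–C15 with retention of the alkene geometry.

Step 18
Reactants: 23 coupled ester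
Product: 24 15-{[11-(triethylsilyloxy)eudesman-4α-yl]oxy}labda-8(17),13E-dien-19-ol
Conditions: LiAlH4, THF, reflux
Reagents that add atoms: none
Why: Hydride reduction of the shielded neopentyl ester gives the C19 primary alcohol and releases the auxiliary for recovery, while the alkenes, the allylic ether and the silyl ether are inert to LiAlH4.

Step 19
Reactants: 24 C19 alcohol
Product: 25 15-{[11-(triethylsilyloxy)eudesman-4α-yl]oxy}labda-8(17),13E-dien-19-al
Conditions: Dess–Martin periodinane, pyridine, CH2Cl2, 0 °C to rt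
Reagents that add atoms: none
Why: Dess–Martin oxidation takes the neopentyl primary alcohol to the aldehyde, which has no α-hydrogen and so cannot epimerise.

Step 20
Reactants: 25 C19 aldehyde
Product: 26 15-{[11-(triethylsilyloxy)eudesman-4α-yl]oxy}labda-8(17),13E-dien-19-oic acid
Conditions: NaClO2, NaH2PO4, 2-methylbut-2-ene, t-BuOH–H2O, rt
Reagents that add atoms: sodium chlorite, [Na+].[O-]Cl=O
Why: Pinnick oxidation with 2-methylbut-2-ene as hypochlorite scavenger converts the aldehyde into the acid without touching the two alkenes or the ether.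

Step 21
Reactants: 26 silyl-protected acid
Product: 27 15-[(11-hydroxyeudesman-4α-yl)oxy]labda-8(17),13E-dien-19-oic acid (target; labdane 4S,5R,9S,10R, eudesmane 4R,5R,7R,10R)
Conditions: Bu4NF, THF, rt to 40 °C; pH 5 phosphate buffer
Reagents that add atoms: none
Why: Fluoride-induced desilylation under non-acidic conditions frees the C11 hydroxyl of the eudesmane while the acid-sensitive tertiary allylic ether stays intact.

**Compound list**

1 | geranylacetone, (5E)-6,10-dimethylundeca-5,9-dien-2-one | CC(=O)CC/C=C(\C)CCC=C(C)C | starting material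
2 | 2-[(3E)-4,8-dimethylnona-3,7-dien-1-yl]-2-methyl-1,3-dioxolane | CC1(CC/C=C(\C)CCC=C(C)C)OCCO1 | intermediate
3 | (2E,6E)-2,6-dimethyl-9-(2-methyl-1,3-dioxolan-2-yl)nona-2,6-dien-1-ol | CC1(CC/C=C(\C)CC/C=C(\C)CO)OCCO1 | intermediate
4 | 2-[(3E,7E)-9-bromo-4,8-dimethylnona-3,7-dien-1-yl]-2-methyl-1,3-dioxolane | CC1(CC/C=C(\C)CC/C=C(\C)CBr)OCCO1 | intermediate
5 | methyl 2-methyl-3-oxobutanoate (racemic) | COC(=O)C(C)C(C)=O | starting material
6 | (−)-8-phenylmenthol, (1R,2S,5R)-5-methyl-2-(2-phenylpropan-2-yl)cyclohexan-1-ol | O[C@@H]1C[C@H](C)CC[C@H]1C(C)(C)c1ccccc1 | starting material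
7 | (−)-8-phenylmenthyl 2-methyl-3-oxobutanoate (C2 epimers) | CC(=O)C(C)C(=O)O[C@@H]1C[C@H](C)CC[C@H]1C(C)(C)c1ccccc1 | intermediate
8 | (−)-8-phenylmenthyl (6E,10E)-2,6,10-trimethyl-13-(2-methyl-1,3-dioxolan-2-yl)-3-oxotrideca-6,10-dienoate (C2 epimers) | CC1(CC/C=C(\C)CC/C=C(\C)CCC(=O)C(C)C(=O)O[C@@H]2C[C@H](C)CC[C@H]2C(C)(C)c2ccccc2)OCCO1 | intermediate
9 | (−)-8-phenylmenthyl 13,13-(ethylenedioxy)-3-oxo-14,15-dinorlabd-8(17)-en-19-oate | C=C1CC[C@@H]2[C@](C)(CCC(=O)[C@]2(C)C(=O)O[C@@H]2C[C@H](C)CC[C@H]2C(C)(C)c2ccccc2)[C@H]1CCC1(C)OCCO1 | intermediate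
10 | (−)-8-phenylmenthyl 13,13-(ethylenedioxy)-3β-hydroxy-14,15-dinorlabd-8(17)-en-19-oate | C=C1CC[C@@H]2[C@](C)(CC[C@H](O)[C@]2(C)C(=O)O[C@@H]2C[C@H](C)CC[C@H]2C(C)(C)c2ccccc2)[C@H]1CCC1(C)OCCO1 | intermediate
11 | (−)-8-phenylmenthyl 13,13-(ethylenedioxy)-3β-[(imidazol-1-ylcarbonothioyl)oxy]-14,15-dinorlabd-8(17)-en-19-oate | C=C1CC[C@@H]2[C@](C)(CC[C@H](OC(=S)n3ccnc3)[C@]2(C)C(=O)O[C@@H]2C[C@H](C)CC[C@H]2C(C)(C)c2ccccc2)[C@H]1CCC1(C)OCCO1 | intermediate
12 | (−)-8-phenylmenthyl 13,13-(ethylenedioxy)-14,15-dinorlabd-8(17)-en-19-oate | C=C1CC[C@@H]2[C@](C)(CCC[C@]2(C)C(=O)O[C@@H]2C[C@H](C)CC[C@H]2C(C)(C)c2ccccc2)[C@H]1CCC1(C)OCCO1 | intermediate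
13 | (−)-8-phenylmenthyl 13-oxo-14,15-dinorlabd-8(17)-en-19-oate | C=C1CC[C@@H]2[C@](C)(CCC[C@]2(C)C(=O)O[C@@H]2C[C@H](C)CC[C@H]2C(C)(C)c2ccccc2)[C@H]1CCC(C)=O | intermediate
14 | (−)-8-phenylmenthyl 13-[(diethoxyphosphoryl)oxy]-15,16-dinorlabda-8(17),13-dien-19-oate | C=C1CC[C@@H]2[C@](C)(CCC[C@]2(C)C(=O)O[C@@H]2C[C@H](C)CC[C@H]2C(C)(C)c2ccccc2)[C@H]1CCC(=C)OP(=O)(OCC)OCC | intermediate (not isolated)
15 | (−)-8-phenylmenthyl 15,16-dinorlabd-8(17)-en-13-yn-19-oate | C=C1CC[C@@H]2[C@](C)(CCC[C@]2(C)C(=O)O[C@@H]2C[C@H](C)CC[C@H]2C(C)(C)c2ccccc2)[C@H]1CCC#C | intermediate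
16 | (+)-β-eudesmol, eudesm-4(15)-en-11-ol | C=C1CCC[C@]2(C)CC[C@@H](C(C)(C)O)C[C@H]21 | starting material
17 | 11-(triethylsilyloxy)eudesm-4(15)-ene | C=C1CCC[C@]2(C)CC[C@@H](C(C)(C)O[Si](CC)(CC)CC)C[C@H]21 | intermediate
18 | 4α,15-epoxy-11-(triethylsilyloxy)eudesmane | C1O[C@@]12CCC[C@]3(C)CC[C@@H](C(C)(C)O[Si](CC)(CC)CC)C[C@H]32 | intermediate
19 | 11-(triethylsilyloxy)eudesman-4α-ol | O[C@]1(C)CCC[C@]2(C)CC[C@@H](C(C)(C)O[Si](CC)(CC)CC)C[C@H]21 | intermediate
20 | 4α-[(methylsulfanyl)methoxy]-11-(triethylsilyloxy)eudesmane | CSCO[C@]1(C)CCC[C@]2(C)CC[C@@H](C(C)(C)O[Si](CC)(CC)CC)C[C@H]21 | intermediate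
21 | 4α-(chloromethoxy)-11-(triethylsilyloxy)eudesmane | ClCO[C@]1(C)CCC[C@]2(C)CC[C@@H](C(C)(C)O[Si](CC)(CC)CC)C[C@H]21 | intermediate
22 | (−)-8-phenylmenthyl 14-(dimethylalumanyl)-15-norlabda-8(17),13E-dien-19-oate | C=C1CC[C@@H]2[C@](C)(CCC[C@]2(C)C(=O)O[C@@H]2C[C@H](C)CC[C@H]2C(C)(C)c2ccccc2)[C@H]1CC/C(C)=C/[Al](C)C | intermediate (not isolated)
23 | (−)-8-phenylmenthyl 15-{[11-(triethylsilyloxy)eudesman-4α-yl]oxy}labda-8(17),13E-dien-19-oate | C=C1CC[C@@H]2[C@](C)(CCC[C@]2(C)C(=O)O[C@@H]2C[C@H](C)CC[C@H]2C(C)(C)c2ccccc2)[C@H]1CC/C(C)=C/CO[C@]1(C)CCC[C@]2(C)CC[C@@H](C(C)(C)O[Si](CC)(CC)CC)C[C@H]21 | intermediate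
24 | 15-{[11-(triethylsilyloxy)eudesman-4α-yl]oxy}labda-8(17),13E-dien-19-ol | C=C1CC[C@@H]2[C@](C)(CCC[C@]2(C)CO)[C@H]1CC/C(C)=C/CO[C@]1(C)CCC[C@]2(C)CC[C@@H](C(C)(C)O[Si](CC)(CC)CC)C[C@H]21 | intermediate
25 | 15-{[11-(triethylsilyloxy)eudesman-4α-yl]oxy}labda-8(17),13E-dien-19-al | C=C1CC[C@@H]2[C@](C)(CCC[C@]2(C)C=O)[C@H]1CC/C(C)=C/CO[C@]1(C)CCC[C@]2(C)CC[C@@H](C(C)(C)O[Si](CC)(CC)CC)C[C@H]21 | intermediate
26 | 15-{[11-(triethylsilyloxy)eudesman-4α-yl]oxy}labda-8(17),13E-dien-19-oic acid | C=C1CC[C@@H]2[C@](C)(CCC[C@]2(C)C(=O)O)[C@H]1CC/C(C)=C/CO[C@]1(C)CCC[C@]2(C)CC[C@@H](C(C)(C)O[Si](CC)(CC)CC)C[C@H]21 | intermediate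
27 | 15-[(11-hydroxyeudesman-4α-yl)oxy]labda-8(17),13E-dien-19-oic acid | C=C1CC[C@@H]2[C@](C)(CCC[C@]2(C)C(=O)O)[C@H]1CC/C(C)=C/CO[C@]1(C)CCC[C@]2(C)CC[C@@H](C(C)(C)O)C[C@H]21 | target

**Step count**
Total: 21 steps. Longest linear sequence: 15 steps (steps 1–3, 5–11 and 17–21, from geranylacetone).

**Steps most likely to fail**

Step 6: the dioxolane may be solvolysed in the acidic, metal-acetate-laden medium while the cyclisation runs, which would leave two ketones that the borohydride reduction of step 7 cannot tell apart. The fallback sets out from 8. PPTS in aqueous acetone removes the ketal first and gives (−)-8-phenylmenthyl (6E,10E)-2,6,10-trimethyl-3,14-dioxopentadeca-6,10-dienoate F1. The same Mn(OAc)3/Cu(OAc)2 cyclisation, now with no acid-labile group, should give (−)-8-phenylmenthyl 3,13-dioxo-14,15-dinorlabd-8(17)-en-19-oate F2. Ketalisation with 1,2-bis(trimethylsilyloxy)ethane and catalytic Me3SiOTf at −78 °C should then select the unhindered side-chain ketone, because the C3 ketone sits next to the quaternary C4 within a β-keto ester, and the route is rejoined at 9.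

Step 17: the Lewis-acidic aluminium centre may ionise the tertiary alkoxymethyl chloride to an oxocarbenium ion that loses formaldehyde, or a methyl group may be transferred in place of the alkenyl group. The fallback sets out from 15 and 19 and makes the C15–O bond instead of the C14–C15 bond. Carboalumination of 15 as before gives 22, which is turned into its aluminate with n-BuLi and hydroxymethylated with paraformaldehyde to (−)-8-phenylmenthyl 15-hydroxylabda-8(17),13E-dien-19-oate F3. An Appel reaction gives (−)-8-phenylmenthyl 15-bromolabda-8(17),13E-dien-19-oate F4. The potassium alkoxide of 19 (KH, 18-crown-6, THF) is then alkylated with F4 in a Williamson ether synthesis, and the route is rejoined at 23. This path needs neither 20 nor 21, so it also covers a failure of steps 15 and 16.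

Step 13: the peracid may attack both faces of the exocyclic alkene (poor facial selectivity), which would carry the C4 epimer forward. The fallback sets out from 17. Oxymercuration with Hg(OAc)2 in aqueous THF, in which mercurinium formation is reversible and water should enter the tertiary C4 from the open α face, gives 15-(acetoxymercurio)-11-(triethylsilyloxy)eudesman-4α-ol F5. Reduction with NaBH4 and NaOH in the same flask removes the mercury and gives 19 directly, bypassing 18.

**Further compounds**

F1 | step 6 | (−)-8-phenylmenthyl (6E,10E)-2,6,10-trimethyl-3,14-dioxopentadeca-6,10-dienoate | CC(=O)CC/C=C(\C)CC/C=C(\C)CCC(=O)C(C)C(=O)O[C@@H]1C[C@H](C)CC[C@H]1C(C)(C)c1ccccc1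
F2 | step 6 | (−)-8-phenylmenthyl 3,13-dioxo-14,15-dinorlabd-8(17)-en-19-oate | C=C1CC[C@@H]2[C@](C)(CCC(=O)[C@]2(C)C(=O)O[C@@H]2C[C@H](C)CC[C@H]2C(C)(C)c2ccccc2)[C@H]1CCC(C)=O
F3 | step 17 | (−)-8-phenylmenthyl 15-hydroxylabda-8(17),13E-dien-19-oate | C=C1CC[C@@H]2[C@](C)(CCC[C@]2(C)C(=O)O[C@@H]2C[C@H](C)CC[C@H]2C(C)(C)c2ccccc2)[C@H]1CC/C(C)=C/CO
F4 | step 17 | (−)-8-phenylmenthyl 15-bromolabda-8(17),13E-dien-19-oate | C=C1CC[C@@H]2[C@](C)(CCC[C@]2(C)C(=O)O[C@@H]2C[C@H](C)CC[C@H]2C(C)(C)c2ccccc2)[C@H]1CC/C(C)=C/CBr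
F5 | step 13 | 15-(acetoxymercurio)-11-(triethylsilyloxy)eudesman-4α-ol | CC(=O)O[Hg]C[C@@]1(O)CCC[C@]2(C)CC[C@@H](C(C)(C)O[Si](CC)(CC)CC)C[C@H]21
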